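The data were computed for substances that don't exist.

Watch the first hours. I have two earlier flasks and want target at the asked time in flasks that differ in their charge of protic impurity.

| flask | starting material | protic impurity | remark | time |
|---|---|---|---|---|
| epsilon | 0.80 M | 0.047 M | run made earlier |  |
| zeta | 0.80 M | 0.72 M | run made earlier |  |
| ochre | 0.80 M | 0.120 M |  | 30 h |
| teal | 0.80 M | 1.00 M |  | 30 h |
| green | 0.80 M | 0.0600 M |  | 30 h |
| grey | 0.80 M | 0.500 M |  | 30 h |
| violet | 0.80 M | 0.240 M |  | 30 h |

| run | time / h | target / % | starting material / % |
|---|---|---|---|
| epsilon | 4.00 | 11.5 | 70.0 |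
| epsilon | 8.00 | 18.0 | 53.4 |
| epsilon | 12.0 | 24.4 | 43.3 |
| epsilon | 15.0 | 28.4 | 38.8 |
| epsilon | 20.0 | 31.9 | 32.8 |
| epsilon | 25.0 | 34.8 | 28.9 |
| epsilon | 30.0 | 37.6 | 25.7 |
| zeta | 1.50 | 4.2 | 54.6 |
| zeta | 5.00 | 7.7 | 22.3 |
| zeta | 8.00 | 8.8 | 14.2 |
| zeta | 12.0 | 10.3 | 9.2 |
| zeta | 20.0 | 10.4 | 4.6 |
| zeta | 25.0 | 10.5 | 3.8 |
| zeta | 30.0 | 10.2 | 4.1 |

(scatter of a reading: 0.5 percentage points)

* the flasks put in order of amount of target, in percent of the starting material charged, best first, at 30 h (ochre / teal / green / grey / violet)
* the amount of target, in percent of the starting material charged of the flask you put first, at 30 h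
* the amount of target, in percent of the starting material charged of the flask you put last, at 30 h

- a reading or a percentage of target counts all its forms, free or not
- a reading of starting material is of its free form alone

I read the last row of zeta first. Target 10.2% and starting material 4.1% leave 85.7% of the charge unseen, and the impurity charge is 90.0% of the starting-material charge, so I take each impurity to remove one starting material. That leaves epsilon 94.1%. This free share is one minus the impurity charge over the starting-material charge. Epsilon's last row then gives 39.9% target per free charge.

Ordering the flasks costs me one multiplication each: green 37.0%, ochre 34.0%, violet 28.0%, grey 15.0%. Zeta warns me, though: the same product gives it 3.99% against a reading of 10.2%, so I trust the rule less as the free share shrinks. Teal's free share is −25.0%, so the rule says nothing there. I expect teal last, below zeta's reading, and I have no number of my own for it.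

The forecast gives green > ochre > violet > grey > teal, with 37% for the first flask and 6.5% for the last, on the ground that “More impurity should therefore mean less target”. Its order is mine, and the low figure is its own.

The flask gives green > ochre > violet > grey > teal, with 36.4% and 5.78%, so the forecast stands on all three.

    starting material ⇌ target (K = 1.70, k = 0.0330 h⁻¹)
    target ⇌ isomer of the product (K = 0.600, k = 0.00905 h⁻¹)
    isomer of the product ⇌ starting material (k = 0.0329 h⁻¹)
    starting material + target ⇌ idle adduct, settled at all times (K = 1.04 M⁻¹)
    starting material + protic impurity → quenched substrate (k = 0.602 M⁻¹ h⁻¹)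

In green, half of the quench's turnover up to 30.0 h is done by 1.56 h. At 30.0 h, 0.16% of green's impurity charge is left unbound, with 26% of its starting material still free, and the impurity is the limiting reagent of that step. Starting material's use by the forward step to target, over its use by the quench, climbs from 0.91 just after the start to 12 at 7.23 h.

For green read at 20 h, epsilon's reading at that time over 94.1%, times green's free share, gives 31.3%. The computed flask holds 31.4%.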